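**Retrosynthetic overview**

- Target = ring A (cis-4-bromo-3,3-dimethylcyclohexanol) joined through one CH2 to a cis-fused bromohydrindane (cyclopentane ring B, cyclohexane ring C; hydrindane numbering C1–C7a) that is bridged by the γ-lactone ring D (C3a–CO–O–C7).
- Last step: hydrogenation of a C1 exocyclic alkene. Key disconnection: the C1–C7a bond of ring B together with the lactone O–C7 bond, leading back to a 1,6-enynoic acid in which ring C is a cyclohexene and its quaternary carbon (C3a) carries both CO2H and the butynyl chain.
- Enabling feature: in the target the C7a–C1 bond and the C7–O bond are trans-diaxial on adjacent ring-C carbons (a former trisubstituted C7a=C7 alkene), and both the two-carbon tether and the carboxyl spring from the same quaternary C3a. This is the pattern of an anti carbo-oxygenation of that alkene by a tethered alkyne and a tethered acid.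
- The enynoic acid comes from the acetylide of a (1R,6R)-6-bromocyclohexene acid and the ring-A ketone. Ring C comes from a Diels–Alder reaction of a (Z)-3-bromoacrylate (Br cis to the ester) followed by reductive allylic transposition. Ring A comes from an enantiospecific bromonium cyclisation.
- Order of ring formation: ring A (step 5), ring C (step 9), then ring D and ring B in one operation (step 15); no ring is closed after that step.

Key step: step 15

Assumptions: (a) the L-series fructose-derived ketone catalyst is taken as the one that delivers the S epoxide 2 (usual spiro transition-state model); (b) 1-phenylethylamine is written as the resolving base for acid 18; the enantiomer that gives the less soluble salt with the wanted (1R,6R)-acid is meant.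

**Route**

Step 1
Reactants: 1 6-methylhept-5-en-2-one
Product: 2 4-[(2S)-3,3-dimethyloxiran-2-yl]butan-2-one
Conditions: L-series fructose-derived ketone catalyst (30 mol %), Oxone, K2CO3, Bu4NHSO4 (cat.), MeCN/CH2(OMe)2/aq. buffer pH 10.5, 0 °C
Reagents that add atoms: potassium peroxymonosulfate (Oxone, KHSO5) [K+].[O-]S(=O)(=O)OO
Why: Shi asymmetric epoxidation; the chiral dioxirane attacks the electron-rich trisubstituted alkene through the spiro transition state and sets the S configuration at the epoxide CH carbon, which becomes the bromine-bearing stereocenter of ring A.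

Step 2
Reactants: 2 4-[(2S)-3,3-dimethyloxiran-2-yl]butan-2-one
Product: 4 4-[(2S)-3,3-dimethyloxiran-2-yl]but-1-en-2-yl trifluoromethanesulfonate, via lithium enolate 3 (not isolated)
Conditions: LDA, THF, −78 °C; then PhNTf2, −78 → 0 °C
Reagents that add atoms: N-phenylbis(trifluoromethanesulfonimide) FC(F)(F)S(=O)(=O)N(c1ccccc1)S(=O)(=O)C(F)(F)F
Why: Kinetic deprotonation of the methyl ketone gives the terminal enolate, which is O-sulfonylated (enol triflate formation); the trisubstituted epoxide is inert to LDA at −78 °C.

Step 3
Reactants: 4 4-[(2S)-3,3-dimethyloxiran-2-yl]but-1-en-2-yl trifluoromethanesulfonate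
Product: 5 {4-[(2S)-3,3-dimethyloxiran-2-yl]-2-methylidenebutyl}trimethylsilane
Conditions: Me3SiCH2MgCl, Pd(PPh3)4 (5 mol %), THF, 0 °C → rt
Reagents that add atoms: (trimethylsilyl)methylmagnesium chloride C[Si](C)(C)C[Mg]Cl
Why: Kumada coupling of the alkenyl triflate under a zerovalent palladium catalyst gives the 2-substituted allylsilane; the hindered epoxide should survive the short contact with the Grignard reagent.

Step 4
Reactants: 5 {4-[(2S)-3,3-dimethyloxiran-2-yl]-2-methylidenebutyl}trimethylsilane
Product: 6 (3R)-3-bromo-2-methyl-6-[(trimethylsilyl)methyl]hept-6-en-2-ol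
Conditions: Li2NiBr4, THF, 0 °C; pH 7 buffer work-up
Reagents that add atoms: dilithium tetrabromonickelate [Li+].[Li+].Br[Ni-2](Br)(Br)Br
Why: SN2 opening of the epoxide by bromide at the less substituted carbon (nearly neutral bromide source) inverts that carbon and should give the R secondary bromide next to the tertiary alcohol.

Step 5
Reactants: 6 (3R)-3-bromo-2-methyl-6-[(trimethylsilyl)methyl]hept-6-en-2-ol
Product: 7 (2R)-2-bromo-1,1-dimethyl-4-methylidenecyclohexane
Conditions: Bi(OTf)3 (5 mol %), CH2Cl2–(CF3)2CHOH (4:1), −20 °C, high dilution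
Reagents that add atoms: none
Why: Ionisation of the tertiary alcohol with participation of the neighbouring bromine gives a bromonium ion of fixed configuration that is opened at its tertiary carbon by the allylsilane (bromonium-induced cation–olefin cyclisation, chair transition state, allylsilane termination), so the C–Br stereocenter is carried over unchanged and loss of silicon leaves the exocyclic methylene.

Step 6
Reactants: 7 (2R)-2-bromo-1,1-dimethyl-4-methylidenecyclohexane
Product: 9 (4R)-4-bromo-3,3-dimethylcyclohexan-1-one, via secondary ozonide 8 (not isolated)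
Conditions: O3, CH2Cl2, −78 °C; then Me2S, −78 °C → rt
Reagents that add atoms: ozone O=[O+][O-]
Why: Ozonolysis of the 1,1-disubstituted alkene with reductive work-up gives the ketone; the secondary bromide and its stereocenter are untouched.

Step 7
Reactants: 10 methyl prop-2-ynoate; 11 prop-2-enal
Product: 12 methyl (2Z)-2-(bromomethylidene)-5-oxopentanoate
Conditions: Pd(OAc)2 (5 mol %), LiBr (excess), AcOH, rt
Reagents that add atoms: lithium bromide [Li+].[Br-]
Why: Three-component halopalladation/conjugate addition/protonolysis under divalent palladium: bromide adds to the β-carbon of the alkynoate anti to palladium, the alkenylpalladium inserts acrolein, and the palladium enolate is protonated (excess bromide suppresses β-hydride elimination), which fixes Br cis to the ester.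

Step 8
Reactants: 13 (2E)-2-methylbut-2-enal
Product: 14 (1E)-2-methylbuta-1,3-dien-1-yl acetate
Conditions: isopropenyl acetate, TsOH (cat.), 95 °C, acetone distilled off
Reagents that add atoms: isopropenyl acetate CC(=C)OC(C)=O
Why: Acid-catalysed dienol acetate formation (transacylation) from the γ-enolisable enal gives the 1-acetoxy diene, mainly as the E isomer, which is the one that reacts in step 9.

Step 9
Reactants: 12 methyl (2Z)-2-(bromomethylidene)-5-oxopentanoate; 14 (1E)-2-methylbuta-1,3-dien-1-yl acetate
Product: 15 methyl (1R*,2S*,6R*)-2-(acetyloxy)-6-bromo-3-methyl-1-(3-oxopropyl)cyclohex-3-ene-1-carboxylate (racemic)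
Conditions: toluene, BHT (cat.), 140 °C, sealed tube
Reagents that add atoms: none
Why: Normal-demand Diels–Alder reaction; the acetoxy group directs the oxygenated diene terminus to the ester-bearing carbon, suprafacial addition turns the Z geometry into the cis relation of Br and CO2Me at the two new stereocenters, and the acetate epimers (endo expected to prevail) converge in step 10.

Step 10
Reactants: 15 methyl (1R*,2S*,6R*)-2-(acetyloxy)-6-bromo-3-methyl-1-(3-oxopropyl)cyclohex-3-ene-1-carboxylate (racemic)
Product: 16 methyl (1R*,6R*)-6-bromo-3-methyl-1-(3-oxopropyl)cyclohex-2-ene-1-carboxylate (racemic)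
Conditions: Pd(PPh3)4 (5 mol %), Ph2SiH2, ZnCl2 (20 mol %), THF, rt
Reagents that add atoms: none
Why: Tsuji–Trost-type ionisation of the allylic acetate to a π-allylpalladium complex and hydride transfer to the less hindered allyl terminus (the one remote from the quaternary carbon) moves the double bond next to the quaternary carbon (reductive allylic transposition); this hydride system should leave the saturated aldehyde and the alkyl bromide alone.

Step 11
Reactants: 16 methyl (1R*,6R*)-6-bromo-3-methyl-1-(3-oxopropyl)cyclohex-2-ene-1-carboxylate (racemic)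
Product: 17 methyl (1R*,6R*)-6-bromo-1-(but-3-yn-1-yl)-3-methylcyclohex-2-ene-1-carboxylate (racemic)
Conditions: dimethyl (1-diazo-2-oxopropyl)phosphonate, K2CO3, MeOH, 0 °C → rt
Reagents that add atoms: dimethyl (1-diazo-2-oxopropyl)phosphonate COP(=O)(OC)C(=[N+]=[N-])C(C)=O
Why: Seyferth–Gilbert homologation turns the aldehyde into the terminal alkyne under mild base, which the β-bromo ester tolerates because its α-carbon is quaternary (no E1cB path).

Step 12
Reactants: 17 methyl (1R*,6R*)-6-bromo-1-(but-3-yn-1-yl)-3-methylcyclohex-2-ene-1-carboxylate (racemic)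
Product: 18 (1R*,6R*)-6-bromo-1-(but-3-yn-1-yl)-3-methylcyclohex-2-ene-1-carboxylic acid (racemic)
Conditions: LiI, EtOAc, reflux; then cold 1 M HCl work-up
Reagents that add atoms: none
Why: SN2 dealkylation of the hindered methyl ester at the methyl carbon by iodide avoids both attack at the neopentyl acyl carbon and basic conditions that could eliminate HBr.

Step 13
Reactants: 18 (1R*,6R*)-6-bromo-1-(but-3-yn-1-yl)-3-methylcyclohex-2-ene-1-carboxylic acid (racemic); 19 1-phenylethan-1-amine (the enantiomer that crystallises the (1R,6R)-acid, chosen by trial)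
Product: 21 (1R,6R)-6-bromo-1-(but-3-yn-1-yl)-3-methylcyclohex-2-ene-1-carboxylic acid, via phenylethylammonium salt 20 (not isolated)
Conditions: 19 (0.5 equiv), EtOAc/i-PrOH, fractional crystallisation; the filtered salt is decomposed directly with cold 1 M HCl/Et2O
Reagents that add atoms: none
Why: Classical resolution by diastereomeric salt formation; no covalent bond at a stereocenter is touched, and the quaternary α-carbon cannot epimerise.

Step 14
Reactants: 21 (1R,6R)-6-bromo-1-(but-3-yn-1-yl)-3-methylcyclohex-2-ene-1-carboxylic acid; 9 (4R)-4-bromo-3,3-dimethylcyclohexan-1-one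
Product: 23 (1R,6R)-6-bromo-1-{4-[(1S,4R)-4-bromo-1-hydroxy-3,3-dimethylcyclohexyl]but-3-yn-1-yl}-3-methylcyclohex-2-ene-1-carboxylic acid, via dilithium alkynide carboxylate 22 (not isolated)
Conditions: LDA (2.2 equiv), THF, −78 °C; anhydrous CeCl3; then 9, −78 °C; aq. NH4Cl, then citric acid to pH 3
Reagents that add atoms: none
Why: 1,2-Addition of the cerium-modified acetylide to the ketone from the equatorial direction (the axial face is screened by the axial 3-methyl group) on the chair with equatorial bromine gives the axial tertiary alcohol cis to Br; this control is only conformational, so the carbinol epimer arising from the chair with axial bromine is expected as a by-product and is removed by chromatography.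

Step 15
Reactants: 23 (1R,6R)-6-bromo-1-{4-[(1S,4R)-4-bromo-1-hydroxy-3,3-dimethylcyclohexyl]but-3-yn-1-yl}-3-methylcyclohex-2-ene-1-carboxylic acid
Product: 24 (3aR,4R,7S,7aS)-4-bromo-1-{(Z)-[(1S,4R)-4-bromo-1-hydroxy-3,3-dimethylcyclohexyl]methylidene}-7-hydroxy-7-methyloctahydro-3aH-indene-3a-carboxylic acid 3a,7-lactone
Conditions: [Au{P(t-Bu)2(biphenyl-2-yl)}(NCMe)]SbF6 (5 mol %), CH2Cl2, −20 °C → rt
Reagents that add atoms: none
Why: Cationic monovalent gold activates the alkyne; the ring alkene attacks its internal carbon in a 5-exo-dig mode through its CH carbon (C2 of the cyclohexene, the future C7a) from the face on which the butynyl tether hangs, closing ring B and placing positive charge on the methyl-bearing carbon (future C7), which is captured from the opposite face by the carboxyl oxygen held on the same quaternary carbon (5-exo closure of lactone ring D); protodeauration of the alkenylgold then releases the catalyst and the Z exocyclic alkene. The closest known reaction type is the gold-catalysed carbocyclisation of 1,6-enynes with capture by an oxygen nucleophile (hydroxy- or alkoxycyclisation), including enyne cyclisations terminated by a tethered carboxylic acid. The two new stereocenters, C7a and C7, are controlled by the quaternary C3a alone: the tether can only reach the alkene face it is attached on, and the stereospecific anti addition puts the oxygen on the other face, where the carboxyl already is, which gives the trans-diaxial C–C/C–O pair and the cis fusion of rings B and C. The step needs chemoselectivity for alkene attack over direct 6-exo-dig addition of CO2H to the alkyne and over Meyer–Schuster rearrangement of the free propargylic alcohol; the nucleophilic trisubstituted alkene placed for a 5-exo attack, the bulky carbinol on the distal alkyne carbon (which also disfavours the 6-endo mode), the non-basic medium and the low temperature should secure it. The two alkyl bromides are inert to the catalyst.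

Step 16
Reactants: 24 (3aR,4R,7S,7aS)-4-bromo-1-{(Z)-[(1S,4R)-4-bromo-1-hydroxy-3,3-dimethylcyclohexyl]methylidene}-7-hydroxy-7-methyloctahydro-3aH-indene-3a-carboxylic acid 3a,7-lactone
Product: 25 (1R,3aR,4R,7S,7aS)-4-bromo-1-{[(1R,4R)-4-bromo-1-hydroxy-3,3-dimethylcyclohexyl]methyl}-7-hydroxy-7-methyloctahydro-3aH-indene-3a-carboxylic acid 3a,7-lactone (target)
Conditions: H2 (1 atm), [Ir(cod)(PCy3)(py)]PF6 (5 mol %), CH2Cl2, rt
Reagents that add atoms: none
Why: Hydroxyl-assisted homogeneous hydrogenation of the exocyclic trisubstituted alkene; H2 should add to the convex face of ring B, away from the axial hydrogens of ring C under the concave face, which sets C1 with its CH2 link cis to C7 as in the target, while alkyl bromides and the lactone are inert.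

**Compound list**

1 | 6-methylhept-5-en-2-one | CC(=O)CCC=C(C)C | starting material
2 | 4-[(2S)-3,3-dimethyloxiran-2-yl]butan-2-one | CC1(C)O[C@H]1CCC(C)=O | intermediate
3 | lithium 4-[(2S)-3,3-dimethyloxiran-2-yl]but-1-en-2-olate | CC1(C)O[C@H]1CCC(=C)O[Li] | intermediate
4 | 4-[(2S)-3,3-dimethyloxiran-2-yl]but-1-en-2-yl trifluoromethanesulfonate | CC1(C)O[C@H]1CCC(=C)OS(=O)(=O)C(F)(F)F | intermediate
5 | {4-[(2S)-3,3-dimethyloxiran-2-yl]-2-methylidenebutyl}trimethylsilane | CC1(C)O[C@H]1CCC(=C)C[Si](C)(C)C | intermediate
6 | (3R)-3-bromo-2-methyl-6-[(trimethylsilyl)methyl]hept-6-en-2-ol | CC(C)(O)[C@H](Br)CCC(=C)C[Si](C)(C)C | intermediate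
7 | (2R)-2-bromo-1,1-dimethyl-4-methylidenecyclohexane | CC1(C)CC(=C)CC[C@H]1Br | intermediate
8 | (8R)-8-bromo-7,7-dimethyl-1,2,4-trioxaspiro[4.5]decane (secondary ozonide, mixture at the spiro carbon) | CC1(C)CC2(CC[C@H]1Br)OCOO2 | intermediate
9 | (4R)-4-bromo-3,3-dimethylcyclohexan-1-one | CC1(C)CC(=O)CC[C@H]1Br | intermediate
10 | methyl prop-2-ynoate | C#CC(=O)OC | starting material
11 | prop-2-enal | C=CC=O | starting material
12 | methyl (2Z)-2-(bromomethylidene)-5-oxopentanoate | COC(=O)/C(CCC=O)=C\Br | intermediate
13 | (2E)-2-methylbut-2-enal | C/C=C(\C)C=O | starting material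
14 | (1E)-2-methylbuta-1,3-dien-1-yl acetate | CC(=O)O/C=C(\C)C=C | intermediate
15 | methyl (1R*,2S*,6R*)-2-(acetyloxy)-6-bromo-3-methyl-1-(3-oxopropyl)cyclohex-3-ene-1-carboxylate (racemic; enantiomer carried forward is drawn) | O=CCC[C@]1(C(=O)OC)[C@@H](OC(C)=O)C(C)=CC[C@H]1Br | intermediate
16 | methyl (1R*,6R*)-6-bromo-3-methyl-1-(3-oxopropyl)cyclohex-2-ene-1-carboxylate (racemic) | O=CCC[C@]1(C(=O)OC)C=C(C)CC[C@H]1Br | intermediate
17 | methyl (1R*,6R*)-6-bromo-1-(but-3-yn-1-yl)-3-methylcyclohex-2-ene-1-carboxylate (racemic) | C#CCC[C@]1(C(=O)OC)C=C(C)CC[C@H]1Br | intermediate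
18 | (1R*,6R*)-6-bromo-1-(but-3-yn-1-yl)-3-methylcyclohex-2-ene-1-carboxylic acid (racemic) | C#CCC[C@]1(C(=O)O)C=C(C)CC[C@H]1Br | intermediate
19 | 1-phenylethan-1-amine (one enantiomer; configuration of the amine not encoded in the SMILES of 19 and 20) | CC(N)c1ccccc1 | starting material
20 | 1-phenylethan-1-aminium (1R,6R)-6-bromo-1-(but-3-yn-1-yl)-3-methylcyclohex-2-ene-1-carboxylate | C#CCC[C@]1(C(=O)[O-])C=C(C)CC[C@H]1Br.CC([NH3+])c1ccccc1 | intermediate
21 | (1R,6R)-6-bromo-1-(but-3-yn-1-yl)-3-methylcyclohex-2-ene-1-carboxylic acid | C#CCC[C@]1(C(=O)O)C=C(C)CC[C@H]1Br | intermediate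
22 | dilithium alkynide carboxylate of 21 | [Li]C#CCC[C@]1(C(=O)O[Li])C=C(C)CC[C@H]1Br | intermediate
23 | (1R,6R)-6-bromo-1-{4-[(1S,4R)-4-bromo-1-hydroxy-3,3-dimethylcyclohexyl]but-3-yn-1-yl}-3-methylcyclohex-2-ene-1-carboxylic acid | CC1(C)C[C@](O)(C#CCC[C@]2(C(=O)O)C=C(C)CC[C@H]2Br)CC[C@H]1Br | intermediate
24 | (3aR,4R,7S,7aS)-4-bromo-1-{(Z)-[(1S,4R)-4-bromo-1-hydroxy-3,3-dimethylcyclohexyl]methylidene}-7-hydroxy-7-methyloctahydro-3aH-indene-3a-carboxylic acid 3a,7-lactone | CC1(C)C[C@](O)(/C=C2/CC[C@@]34C(=O)O[C@@](C)(CC[C@H]3Br)[C@@H]24)CC[C@H]1Br | intermediate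
25 | (1R,3aR,4R,7S,7aS)-4-bromo-1-{[(1R,4R)-4-bromo-1-hydroxy-3,3-dimethylcyclohexyl]methyl}-7-hydroxy-7-methyloctahydro-3aH-indene-3a-carboxylic acid 3a,7-lactone | CC1(C)C[C@](O)(C[C@H]2CC[C@@]34C(=O)O[C@@](C)(CC[C@H]3Br)[C@@H]24)CC[C@H]1Br | target

**Step count and risks**

Total steps: 16. Longest linear sequence: 9 steps (10 → 12 → 15 → 16 → 17 → 18 → 21 → 23 → 24 → 25; the ring-A branch 1 → 9 → 23 → 25 is equally long).

Steps most likely to fail:

Step 15. Capture of the cationic centre by the carboxyl group may lose to direct addition of the acid to the activated alkyne, or to proton loss giving dienes, or the strained lactone may close too slowly. The fallback sets out from 23: the acid is esterified with Me3SiCHN2 to the methyl ester F1. The same gold catalyst in wet 1,4-dioxane should then effect the well-precedented hydroxycyclisation, water adding anti to the new C–C bond, to give the tertiary alcohol F2. Its alkoxide (DBU or NaH, THF) attacks the cis ester and closes the lactone, which returns the route to 24. In this variant ring D closes after ring B.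

Step 10. Ionisation of the acetate at the neopentyl-type allylic position may be slow, or hydride may be delivered to the wrong allyl terminus and leave the double bond where it was. The fallback sets out from 15: treatment with dimethyl (1-diazo-2-oxopropyl)phosphonate and K2CO3 in MeOH converts the aldehyde to the alkyne and methanolyses the acetate, giving the allylic alcohol F3. Periodinane oxidation (1,1,1-triacetoxy-1,1-dihydro-1,2-benziodoxol-3(1H)-one) gives the enone F4, and TsNHNH2 gives the tosylhydrazone F5. Reduction with catecholborane followed by NaOAc and heat then moves the double bond by mechanism (hydride to the C=N carbon, loss of sulfinate, allylic diazene, retro-ene loss of N2 with hydrogen delivered to the far alkene carbon). This returns the route to 17.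

Step 9. The thermal cycloaddition of the trisubstituted bromoacrylate may be too slow relative to polymerisation or decomposition of the diene. The fallback sets out from 12: the aldehyde is first homologated with dimethyl (diazomethyl)phosphonate and KOt-Bu in THF at −78 °C (no methoxide present) to the alkynyl dienophile F6. Without the aldehyde the ester can be activated by a Lewis acid (Me2AlCl, CH2Cl2, −40 °C) for the cycloaddition with 14, giving the acetoxy adduct F7. Reductive allylic transposition with Pd(PPh3)4/NaBH4, now possible because no aldehyde is present, returns the route to 17.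

**Further compounds**

F1 | step 15 | methyl (1R,6R)-6-bromo-1-{4-[(1S,4R)-4-bromo-1-hydroxy-3,3-dimethylcyclohexyl]but-3-yn-1-yl}-3-methylcyclohex-2-ene-1-carboxylate | CC1(C)C[C@](O)(C#CCC[C@]2(C(=O)OC)C=C(C)CC[C@H]2Br)CC[C@H]1Br
F2 | step 15 | methyl (3aR,4R,7S,7aS)-4-bromo-1-{(Z)-[(1S,4R)-4-bromo-1-hydroxy-3,3-dimethylcyclohexyl]methylidene}-7-hydroxy-7-methyloctahydro-3aH-indene-3a-carboxylate | CC1(C)C[C@](O)(/C=C2/CC[C@]3(C(=O)OC)[C@H]2[C@@](C)(O)CC[C@H]3Br)CC[C@H]1Br
F3 | step 10 | methyl (1R*,2S*,6R*)-6-bromo-1-(but-3-yn-1-yl)-2-hydroxy-3-methylcyclohex-3-ene-1-carboxylate (racemic) | C#CCC[C@]1(C(=O)OC)[C@@H](O)C(C)=CC[C@H]1Br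
F4 | step 10 | methyl (1R*,6R*)-6-bromo-1-(but-3-yn-1-yl)-3-methyl-2-oxocyclohex-3-ene-1-carboxylate (racemic) | C#CCC[C@]1(C(=O)OC)C(=O)C(C)=CC[C@H]1Br
F5 | step 10 | methyl (1R*,6R*)-6-bromo-1-(but-3-yn-1-yl)-3-methyl-2-[2-(4-methylbenzenesulfonyl)hydrazinylidene]cyclohex-3-ene-1-carboxylate (racemic) | C#CCC[C@]1(C(=O)OC)C(=NNS(=O)(=O)c2ccc(C)cc2)C(C)=CC[C@H]1Br
F6 | step 9 | methyl (2Z)-2-(bromomethylidene)hex-5-ynoate | COC(=O)/C(CCC#C)=C\Br
F7 | step 9 | methyl (1R*,2S*,6R*)-2-(acetyloxy)-6-bromo-1-(but-3-yn-1-yl)-3-methylcyclohex-3-ene-1-carboxylate (racemic) | C#CCC[C@]1(C(=O)OC)[C@@H](OC(C)=O)C(C)=CC[C@H]1Br
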